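**Retrosynthetic overview**
1. Propolin B comes from tetra-MOM flavanone 18 by global MOM removal. The C2–C1' bond and the C2 stereocentre of 18 come from a rhodium-catalysed asymmetric 1,4-addition of ring-B boronic acid 15 to 5,7-bis(methoxymethoxy)chromone 17.
2. Boronic acid 15 comes from arene 11 by iridium-catalysed C–H borylation at C5, the only ring-B C–H with no ortho substituent, followed by cleavage of the pinacol ester.
3. The strategy rests on the side chain's E-trisubstituted C2''=C3'' alkene, which carries CH3 on C3'' and is separated from C5' of ring B only by the benzylic C1''. Cutting C3''–CH3 and C1''–C2'' gives terminal alkyne 2, AlMe3 8 and benzylic chloride 7.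
4. Alkyne 2 comes from methyl hex-5-ynoate and MeMgBr; chloride 7 comes from 2,3-dihydroxybenzaldehyde by MOM protection, NaBH4 reduction and chlorination.
5. No ring is formed in the route: rings A and C are bought as 5,7-dihydroxychromone and ring B as the aldehyde.

Key step: step 5

Assumption: the (S)-configured biaryl bisphosphine on rhodium is taken to shield the chromone as it shields 2-cyclohexenone, which places the aryl group on the face that gives (2S); if the sense proved opposite, the (R)-ligand would be used in the same step.

**Route**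

Step 1
Reactants: 1 methyl hex-5-ynoate
Product: 2 2-methylhept-6-yn-2-ol
Conditions: MeMgBr (3.2 equiv), THF, 0 °C to rt; aq. NH4Cl
Reagents that add atoms: methylmagnesium bromide, C[Mg]Br
Why: Double Grignard addition to the ester should give the tertiary alcohol, the excess reagent covering any deprotonation of the acetylenic C–H, which is restored on quench.

Step 2
Reactants: 3 2,3-dihydroxybenzaldehyde
Product: 4 2,3-bis(methoxymethoxy)benzaldehyde
Conditions: NaH (2.4 equiv), MOMCl (2.4 equiv), DMF, 0 °C to rt
Reagents that add atoms: chloromethyl methyl ether, COCCl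
Why: Williamson-type O-alkylation of both phenoxides, the hydrogen-bonded 2-OH included once it is deprotonated by NaH, should give the bis-MOM ether.

Step 3
Reactants: 4 2,3-bis(methoxymethoxy)benzaldehyde
Product: 5 [2,3-bis(methoxymethoxy)phenyl]methanol
Conditions: NaBH4, MeOH, 0 °C
Reagents that add atoms: none
Why: Borohydride reduction of the aldehyde is chemoselective and leaves the MOM acetals untouched.

Step 4
Reactants: 5 [2,3-bis(methoxymethoxy)phenyl]methanol
Product: 7 2,3-bis(methoxymethoxy)benzyl chloride, via benzylic mesylate 6 (not isolated)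
Conditions: MsCl (1.3 equiv), Et3N (1.5 equiv), LiCl (3 equiv), THF, 0 °C to rt; used promptly after filtration through Et3N-deactivated silica
Reagents that add atoms: lithium chloride, [Li+].[Cl-]; methanesulfonyl chloride, CS(=O)(=O)Cl (its chloride is equally a source of the benzylic chlorine)
Why: Mesylation followed by SN2 displacement by chloride at the electron-rich benzylic carbon should give the chloride under base-buffered conditions that never expose the MOM acetals to acid.

Step 5
Reactants: 2 2-methylhept-6-yn-2-ol; 8 trimethylaluminium; 7 2,3-bis(methoxymethoxy)benzyl chloride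
Product: 11 (6E)-8-[2,3-bis(methoxymethoxy)phenyl]-2,6-dimethyloct-6-en-2-ol, via aluminium alkoxide 9 (not isolated), via alkenylalane 10 (not isolated)
Conditions: 2 (1.2 equiv), AlMe3 (3 equiv per 2), (C5H5)2ZrCl2 (0.25 equiv), CH2Cl2, 0 °C to rt; volatiles including excess AlMe3 removed in vacuo; then 7 (1.0 equiv), Pd(PPh3)4 (5 mol%), THF, rt; aq. KNaC4H4O6 (potassium sodium tartrate) work-up
Reagents that add atoms: trimethylaluminium (compound 8), C[Al](C)C
Why: AlMe3 first converts the tertiary alcohol into its dimethylaluminium alkoxide 9, and the methylzirconium species formed from (C5H5)2ZrCl2 and AlMe3 then adds methyl and metal syn across the terminal alkyne with methyl on the internal carbon, transmetalation to aluminium giving the (E)-2-methylalk-1-enylalane 10 (zirconium-catalysed carboalumination, Negishi). Zerovalent palladium inserts into the benzylic C–Cl bond of 7, the alkenyl group passes from aluminium to palladium with retention, and reductive elimination forms the C1''–C2'' bond, which is the known coupling of alkenylalanes with benzylic halides. No ring is closed and no stereocentre is formed; the stereochemical element set here is the E geometry of C2''=C3'', which follows from the syn addition and the stereoretentive coupling. The selectivities needed are methyl delivery to the internal alkyne carbon, secured by the preference of the bulky metal for the terminal carbon, and transfer of alkenyl rather than methyl to palladium, secured by the faster transmetalation of the sp2 carbon and by stripping off excess AlMe3 before the coupling. The MOM acetals meet only the THF-solvated alkenylalane at room temperature, which should be too weak a Lewis acid to open them, and the benzylic chloride is the only electrophilic site offered to palladium.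

Step 6
Reactants: 11 (6E)-8-[2,3-bis(methoxymethoxy)phenyl]-2,6-dimethyloct-6-en-2-ol
Product: 14 (6E)-8-[2,3-bis(methoxymethoxy)-5-(4,4,5,5-tetramethyl-1,3,2-dioxaborolan-2-yl)phenyl]-2,6-dimethyloct-6-en-2-ol, via O-boryl ether 12 (not isolated), via O-borylated arylboronate 13 (not isolated)
Conditions: HBpin (1.2 equiv), B2pin2 (1.0 equiv), [Ir(OMe)(cod)]2 (1.5 mol%), 4,4'-di-tert-butyl-2,2'-bipyridine (3 mol%), THF, 70 °C; then MeOH, rt
Reagents that add atoms: bis(pinacolato)diboron, CC1(C)OB(OC1(C)C)B1OC(C)(C)C(C)(C)O1
Why: Sterically governed iridium-catalysed aromatic C–H borylation should take place at C5, the only ring C–H flanked by two hydrogens, after the tertiary alcohol has been masked in the flask as its O-boryl ether by HBpin (cleaved again by methanol), while the trisubstituted alkene is too hindered to be hydroborated.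

Step 7
Reactants: 14 (6E)-8-[2,3-bis(methoxymethoxy)-5-(4,4,5,5-tetramethyl-1,3,2-dioxaborolan-2-yl)phenyl]-2,6-dimethyloct-6-en-2-ol
Product: 15 {3-[(2E)-7-hydroxy-3,7-dimethyloct-2-en-1-yl]-4,5-bis(methoxymethoxy)phenyl}boronic acid
Conditions: NaIO4 (3 equiv), NH4OAc (3 equiv), acetone/H2O, rt
Reagents that add atoms: water, O
Why: Periodate cleavage of the pinacol released in the hydrolysis equilibrium drives the ester to the free boronic acid under near-neutral conditions that spare the MOM acetals, the alkene and the tertiary alcohol (oxidative deprotection of pinacol boronates).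

Step 8
Reactants: 16 5,7-dihydroxy-4H-chromen-4-one
Product: 17 5,7-bis(methoxymethoxy)-4H-chromen-4-one
Conditions: NaH (2.5 equiv), MOMCl (2.5 equiv), DMF, 0 °C to rt
Reagents that add atoms: chloromethyl methyl ether, COCCl
Why: O-alkylation of both phenoxides, the chelated 5-OH included once deprotonated by NaH, should give the bis-MOM chromone without opening the pyranone under anhydrous conditions.

Step 9
Reactants: 15 {3-[(2E)-7-hydroxy-3,7-dimethyloct-2-en-1-yl]-4,5-bis(methoxymethoxy)phenyl}boronic acid; 17 5,7-bis(methoxymethoxy)-4H-chromen-4-one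
Product: 18 (2S)-2-{3-[(2E)-7-hydroxy-3,7-dimethyloct-2-en-1-yl]-4,5-bis(methoxymethoxy)phenyl}-5,7-bis(methoxymethoxy)-2,3-dihydro-4H-chromen-4-one
Conditions: 17 (1.3 equiv), [Rh(OH)(cod)]2 (2.5 mol%), (S)-6,6'-dimethoxy-2,2'-bis[bis(3,4,5-trifluorophenyl)phosphino]biphenyl (5.5 mol%), CH2Cl2/H2O, 20–25 °C, no added base
Reagents that add atoms: none
Why: In this rhodium-catalysed asymmetric 1,4-addition of an arylboronic acid to a chromone (Hayashi–Miyaura reaction) the aryl–rhodium species formed by transmetalation inserts C2=C3 on the face left open by the (S)-bisphosphine, which sets C2 as S, and water protonates the oxa-π-allyl rhodium, the electron-poor ligand making the reaction fast enough at room temperature without base so that the flavanone neither ring-opens nor racemises.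

Step 10
Reactants: 18 (2S)-2-{3-[(2E)-7-hydroxy-3,7-dimethyloct-2-en-1-yl]-4,5-bis(methoxymethoxy)phenyl}-5,7-bis(methoxymethoxy)-2,3-dihydro-4H-chromen-4-one
Product: 19 propolin B, (2S)-2-{3,4-dihydroxy-5-[(2E)-7-hydroxy-3,7-dimethyloct-2-en-1-yl]phenyl}-5,7-dihydroxy-2,3-dihydro-4H-chromen-4-one
Conditions: aq. HCl (3 M)/MeOH/THF (about 1:4:1), 35–40 °C, stopped at first full conversion; dilution with pH 6 phosphate buffer and extraction, no basic wash
Reagents that add atoms: none
Why: Acid-catalysed transacetalisation of the four aryl MOM ethers to methanol should free the phenols at an acid strength below that needed to ionise the tertiary alcohol or to close the 4'-phenol onto C3'', and the C2 stereocentre is kept because flavanone ring opening needs base.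

**Compound list**
1 | methyl hex-5-ynoate | C#CCCCC(=O)OC | starting material
2 | 2-methylhept-6-yn-2-ol | C#CCCCC(C)(C)O | intermediate
3 | 2,3-dihydroxybenzaldehyde | O=Cc1cccc(O)c1O | starting material
4 | 2,3-bis(methoxymethoxy)benzaldehyde | O=Cc1cccc(OCOC)c1OCOC | intermediate
5 | [2,3-bis(methoxymethoxy)phenyl]methanol | OCc1cccc(OCOC)c1OCOC | intermediate
6 | 2,3-bis(methoxymethoxy)benzyl methanesulfonate | CS(=O)(=O)OCc1cccc(OCOC)c1OCOC | intermediate (not isolated)
7 | 2,3-bis(methoxymethoxy)benzyl chloride | ClCc1cccc(OCOC)c1OCOC | intermediate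
8 | trimethylaluminium | C[Al](C)C | starting material
9 | dimethylaluminium 2-methylhept-6-yn-2-olate | C#CCCCC(C)(C)O[Al](C)C | intermediate (not isolated)
10 | dimethylaluminium (6E)-7-(dimethylalumanyl)-2,6-dimethylhept-6-en-2-olate | C[Al](C)/C=C(\C)CCCC(C)(C)O[Al](C)C | intermediate (not isolated)
11 | (6E)-8-[2,3-bis(methoxymethoxy)phenyl]-2,6-dimethyloct-6-en-2-ol | C/C(=C\Cc1cccc(OCOC)c1OCOC)CCCC(C)(C)O | intermediate
12 | 2-{[(6E)-8-[2,3-bis(methoxymethoxy)phenyl]-2,6-dimethyloct-6-en-2-yl]oxy}-4,4,5,5-tetramethyl-1,3,2-dioxaborolane | C/C(=C\Cc1cccc(OCOC)c1OCOC)CCCC(C)(C)OB1OC(C)(C)C(C)(C)O1 | intermediate (not isolated)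
13 | 2-{[(6E)-8-[2,3-bis(methoxymethoxy)-5-(4,4,5,5-tetramethyl-1,3,2-dioxaborolan-2-yl)phenyl]-2,6-dimethyloct-6-en-2-yl]oxy}-4,4,5,5-tetramethyl-1,3,2-dioxaborolane | C/C(=C\Cc1cc(B2OC(C)(C)C(C)(C)O2)cc(OCOC)c1OCOC)CCCC(C)(C)OB1OC(C)(C)C(C)(C)O1 | intermediate (not isolated)
14 | (6E)-8-[2,3-bis(methoxymethoxy)-5-(4,4,5,5-tetramethyl-1,3,2-dioxaborolan-2-yl)phenyl]-2,6-dimethyloct-6-en-2-ol | C/C(=C\Cc1cc(B2OC(C)(C)C(C)(C)O2)cc(OCOC)c1OCOC)CCCC(C)(C)O | intermediate
15 | {3-[(2E)-7-hydroxy-3,7-dimethyloct-2-en-1-yl]-4,5-bis(methoxymethoxy)phenyl}boronic acid | C/C(=C\Cc1cc(B(O)O)cc(OCOC)c1OCOC)CCCC(C)(C)O | intermediate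
16 | 5,7-dihydroxy-4H-chromen-4-one | O=c1ccoc2cc(O)cc(O)c12 | starting material
17 | 5,7-bis(methoxymethoxy)-4H-chromen-4-one | O=c1ccoc2cc(OCOC)cc(OCOC)c12 | intermediate
18 | (2S)-2-{3-[(2E)-7-hydroxy-3,7-dimethyloct-2-en-1-yl]-4,5-bis(methoxymethoxy)phenyl}-5,7-bis(methoxymethoxy)-2,3-dihydro-4H-chromen-4-one | C/C(=C\Cc1cc([C@@H]2CC(=O)c3c(OCOC)cc(OCOC)cc3O2)cc(OCOC)c1OCOC)CCCC(C)(C)O | intermediate
19 | propolin B | C/C(=C\Cc1cc([C@@H]2CC(=O)c3c(O)cc(O)cc3O2)cc(O)c1O)CCCC(C)(C)O | target

**Step count**
Total steps: 10. Longest linear sequence: 8 steps (steps 2, 3, 4, 5, 6, 7, 9, 10, from 2,3-dihydroxybenzaldehyde).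

**Steps most likely to fail**

Step 5. Three things may go wrong: methyl may transfer from aluminium to the benzylic palladium species, aluminium may open the MOM acetals, and a regioisomeric methylalumination product cannot be removed after the coupling. The fallback separates the two events and reverses the polarity of the coupling. From 2, the same methylalumination (AlMe3, (C5H5)2ZrCl2, CH2Cl2, by way of 9 and 10) is quenched with I2 in THF at −30 °C to give (6E)-7-iodo-2,6-dimethylhept-6-en-2-ol F1, which can be purified from its regioisomer. From 7, Zn dust and LiCl in THF give [2,3-bis(methoxymethoxy)benzyl]zinc chloride F2. Negishi coupling of F1 with F2 (in excess, to cover slow protonation by the tertiary alcohol) under Pd(OAc)2 and 2-dicyclohexylphosphino-2',6'-dimethoxybiphenyl in THF at rt returns to 11, with no aluminium in the flask that holds the MOM groups.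

Step 9. Insertion into the electron-rich 5,7-dioxygenated chromone may be slow enough for protodeboronation to win, or facial selectivity may be insufficient. The fallback gives up catalytic control of C2 and resolves instead. From 15 and 17, a conjugate addition under cationic divalent palladium (Pd(OCOCF3)2, 2,2'-bipyridine, ClCH2CH2Cl/H2O, 60 °C) gives racemic 2-{3-[(2E)-7-hydroxy-3,7-dimethyloct-2-en-1-yl]-4,5-bis(methoxymethoxy)phenyl}-5,7-bis(methoxymethoxy)-2,3-dihydro-4H-chromen-4-one F3. Its enantiomers are separated by preparative HPLC on amylose tris(3,5-dimethylphenylcarbamate), and the (2S)-enantiomer is 18.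

Step 10. The tertiary alcohol may ionise (methyl ether or elimination), or the freed 4'-phenol may close onto C3'' before the last MOM group has left. The fallback replaces protic solvolysis by Lewis-acid/thiol transacetalisation. From 18, ZnBr2 and propane-1-thiol in CH2Cl2 at 0 °C for a few minutes move the methoxymethyl groups onto sulfur and lead directly to 19; this fallback makes no new compound (F0).

**Further compounds**
F1 | step 5 | (6E)-7-iodo-2,6-dimethylhept-6-en-2-ol | I/C=C(\C)CCCC(C)(C)O
F2 | step 5 | [2,3-bis(methoxymethoxy)benzyl]zinc chloride | Cl[Zn]Cc1cccc(OCOC)c1OCOC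
F3 | step 9 | racemic 2-{3-[(2E)-7-hydroxy-3,7-dimethyloct-2-en-1-yl]-4,5-bis(methoxymethoxy)phenyl}-5,7-bis(methoxymethoxy)-2,3-dihydro-4H-chromen-4-one | C/C(=C\Cc1cc(C2CC(=O)c3c(OCOC)cc(OCOC)cc3O2)cc(OCOC)c1OCOC)CCCC(C)(C)O
F0 | step 10 | none | none
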